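**Retrosynthetic overview**
1. The C2–Cl / C3–Br pair of ring B is a trans-diaxial dihalide retron of a C2=C3 alkene: epoxide on the ring B face anti to C7, chloride at C2, then bromide for hydroxyl at C3 with retention.
2. Ring B is closed last, at C3–C4, by an intramolecular B-alkyl Suzuki–Miyaura coupling. The enabling feature is that C3 is the methyl-bearing sp2 carbon of that C2=C3 retron and C4–C5 is a bare two-carbon link to the spiro carbon C6, so C3–C4 is an unhindered sp2–sp3 bond away from the vicinal quaternary carbons C6/C11.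
3. Both ring B arms on C6 come from one temporary spiro γ-butyrolactone: the lactone carbonyl becomes C5 (then the vinyl group C5=C4), the OCH2CH2 unit becomes C2–C1 (then the Z vinyl iodide at C3).
4. Ring A and the spiro carbon C6 are made together by bromonium-assisted C-alkylation of a β-keto lactone enol; C10 comes from enantioselective bromochlorination of prenol.
5. Order of ring formation: lactone (present in the starting material, later opened) → ring A → ring B.

Key step: step 9

Numbering (chamigrane): C6 spiro; ring A = C6, C7 (bears C14), C8, C9, C10 (Br), C11 (methyls C12, C13); ring B = C6, C1, C2 (Cl), C3 (Br, methyl C15), C4, C5.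
Assumption: on ring B the sp2 carbon C7 sits axial and the quaternary C11 equatorial, so reagents reach C2=C3 anti to C7 and ring openings are trans-diaxial.

**Step 1**
Reactants: 1 3-methylbut-2-en-1-ol (prenol)
Product: 2 (2S)-2-bromo-3-chloro-3-methylbutan-1-ol
Conditions: NBS, ClTi(OiPr)3, chiral tridentate Schiff-base amino alcohol ligand (20 mol %), hexanes, −20 °C
Reagents that add atoms: N-bromosuccinimide O=C1CCC(=O)N1Br; chlorotitanium triisopropoxide CC(C)O[Ti](Cl)(OC(C)C)OC(C)C
Why: Catalytic enantioselective bromochlorination of an allylic alcohol: the ligated titanium alkoxide of 1 directs Br+ to one alkene face and titanium-bound chloride opens the bromonium ion anti at the tertiary carbon, so the stereocenter (later C10) is set by the ligand, whose enantiomer is chosen for 2S.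

**Step 2**
Reactants: 2 (2S)-2-bromo-3-chloro-3-methylbutan-1-ol
Product: 3 (2S)-2-bromo-3-chloro-3-methylbutyl trifluoromethanesulfonate
Conditions: Tf2O, 2,6-lutidine, CH2Cl2, −78 °C
Reagents that add atoms: trifluoromethanesulfonic anhydride O=S(=O)(OS(=O)(=O)C(F)(F)F)C(F)(F)F
Why: O-sulfonylation of the primary alcohol at −78 °C gives a leaving group reactive enough for SN2 at a β-branched carbon; the stereocenter is not involved.

**Step 3**
Reactants: 3 (2S)-2-bromo-3-chloro-3-methylbutyl trifluoromethanesulfonate; 4 3-acetyloxolan-2-one (2-acetyl-γ-butyrolactone)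
Product: 6 3-[(4S)-4-bromo-5-chloro-5-methylhexanoyl]oxolan-2-one, via dilithium dienolate 5 (not isolated)
Conditions: 4, LDA (2.1 equiv), THF, −78 → 0 °C; then 3, −78 °C
Reagents that add atoms: none
Why: γ-Alkylation of a β-dicarbonyl dianion: the non-stabilized carbanion at the acetyl methyl group is the more nucleophilic site and displaces the primary triflate by SN2 at −78 °C, leaving the bromine-bearing stereocenter untouched.

**Step 4**
Reactants: 6 3-[(4S)-4-bromo-5-chloro-5-methylhexanoyl]oxolan-2-one
Product: 7 (5S,9S)-9-bromo-10,10-dimethyl-2-oxaspiro[4.5]decane-1,6-dione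
Conditions: SnCl4 (1.2 equiv), CH2Cl2, −78 → −20 °C
Reagents that add atoms: none
Why: Lewis-acid-promoted intramolecular tert-alkylation of a 1,3-dicarbonyl (the type of SnCl4-promoted β-keto ester cyclization) with bromonium participation: SnCl4 ionizes the tertiary chloride with anchimeric help from the neighbouring bromine, so C10 keeps its configuration, and the tin-chelated Z enol (lactone carbonyl cis to the enol oxygen) attacks C11 through carbon anti to bromine in a chair transition state, which places Br equatorial, the lactone carbonyl C5 equatorial and the lactone CH2 (C1) axial on ring A and so sets C6.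

**Step 5**
Reactants: 7 (5S,9S)-9-bromo-10,10-dimethyl-2-oxaspiro[4.5]decane-1,6-dione
Product: 8 (5S,9S)-9-bromo-10,10-dimethyl-2-oxaspiro[4.5]decane-1,6-diol (epimers at C1 and C6)
Conditions: DIBAL-H (3.3 equiv), CH2Cl2, −78 °C; Rochelle salt work-up
Reagents that add atoms: none
Why: DIBAL-H reduction: at −78 °C the lactone stops at the lactol (stable aluminium hemiacetal) and the ketone gives the carbinol; the two new mixed stereocenters are removed again in steps 6 and 7.

**Step 6**
Reactants: 8 (5S,9S)-9-bromo-10,10-dimethyl-2-oxaspiro[4.5]decane-1,6-diol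
Product: 9 (2S,4S)-4-bromo-2-ethenyl-2-(2-hydroxyethyl)-3,3-dimethylcyclohexan-1-ol (epimers at C1)
Conditions: Ph3PCH3Br, n-BuLi (5 equiv of ylide), THF, 0 °C; then 8, 0 °C → rt
Reagents that add atoms: methyltriphenylphosphonium bromide C[P+](c1ccccc1)(c1ccccc1)c1ccccc1.[Br-]
Why: Wittig methylenation of the lactol through its open hydroxy aldehyde form turns the former lactone carbonyl C5 into the vinyl group C5=C4 and frees the primary alcohol at C2; lithium alkoxides at 0 °C disfavour retro-aldol cleavage of the β-alkoxy aldehyde.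

**Step 7**
Reactants: 9 (2S,4S)-4-bromo-2-ethenyl-2-(2-hydroxyethyl)-3,3-dimethylcyclohexan-1-ol
Product: 10 2-[(1S,3S)-3-bromo-1-ethenyl-2,2-dimethyl-6-oxocyclohexyl]acetaldehyde
Conditions: Dess–Martin periodinane (2.6 equiv), CH2Cl2, rt
Reagents that add atoms: none
Why: Dess–Martin oxidation converts the primary alcohol into the C2 aldehyde and the secondary alcohol back into the C7 ketone in one neutral operation; the quaternary C6 blocks enolization toward it and conjugation of the vinyl group.

**Step 8**
Reactants: 10 2-[(1S,3S)-3-bromo-1-ethenyl-2,2-dimethyl-6-oxocyclohexyl]acetaldehyde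
Product: 11 (2S,4S)-4-bromo-2-ethenyl-2-[(2Z)-3-iodobut-2-en-1-yl]-3,3-dimethylcyclohexan-1-one
Conditions: EtPPh3I, n-BuLi, THF, rt; I2, −78 °C; NaHMDS, −20 °C; then 10, −78 °C
Reagents that add atoms: ethyltriphenylphosphonium iodide CC[P+](c1ccccc1)(c1ccccc1)c1ccccc1.[I-]; iodine [I][I]
Why: Stork–Zhao olefination with the α-iodoethylidene ylide is Z-selective (iodine cis to the C1 methylene) and attacks only the unhindered aldehyde, not the hindered C7 ketone.

**Step 9**
Reactants: 11 (2S,4S)-4-bromo-2-ethenyl-2-[(2Z)-3-iodobut-2-en-1-yl]-3,3-dimethylcyclohexan-1-one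
Product: 13 (4S,6R)-4-bromo-5,5,9-trimethylspiro[5.5]undec-8-en-1-one, via B-alkyl-9-BBN borane 12 (not isolated)
Conditions: 9-BBN (1.3 equiv), THF, 0 °C → rt; then PdCl2(dppf) (10 mol %), AsPh3, Cs2CO3, H2O, DMF, 0.005 M, 45 °C
Reagents that add atoms: none
Why: 9-BBN adds anti-Markovnikov and chemoselectively to the monosubstituted C5=C4 vinyl group (the iodo-substituted trisubstituted alkene and the hindered C7 ketone react far more slowly) to give the primary C4 borane 12; zerovalent palladium then inserts into the C3–I bond with retention of the Z geometry, base-assisted transmetalation transfers C4 from boron, and reductive elimination from the seven-membered palladacycle (Pd, C3, C2, C1, C6, C5, C4) forms the C3–C4 bond. The closest known reaction type is the intramolecular B-alkyl Suzuki–Miyaura coupling of a hydroborated ω-alkenyl vinyl halide, established for five- and six-membered carbocycles. Ring B closes in a six-membered mode by C(sp2)–C(sp3) reductive elimination, with the C2=C3 double bond ending endocyclic. No new stereocenter is formed: C6 and C10 are untouched, and the position and geometry of the C2=C3 alkene are fixed by the Z vinyl iodide, whose iodine is cis to the C1 methylene as the ring requires. The step needs insertion into the vinyl C–I bond and not the secondary neopentyl C10–Br bond (unactivated secondary alkyl bromides do not add to the dppf-ligated catalyst at 45 °C), and cyclization over oligomerization, which the quaternary C6 and high dilution secure; the mild carbonate base spares the C10 bromide.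

**Step 10**
Reactants: 13 (4S,6R)-4-bromo-5,5,9-trimethylspiro[5.5]undec-8-en-1-one
Product: 14 (6S,8S)-8-bromo-3,7,7-trimethyl-11-methylidenespiro[5.5]undec-2-ene [(6S,10S)-10-bromochamigra-2,7(14)-diene]
Conditions: Cp2Ti(μ-Cl)(μ-CH2)AlMe2 (Tebbe reagent, 1.5 equiv), pyridine (cat.), THF/toluene, −40 → 0 °C
Reagents that add atoms: Tebbe reagent C[Al-]1(C)C[Ti]([Cl+]1)(C1C=CC=C1)C1C=CC=C1
Why: Tebbe methylenation: the non-basic titanium methylidene converts the hindered α-quaternary C7 ketone into the C7=C14 methylene without touching the secondary C10 bromide or the ring B alkene; C6 changes only its descriptor.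

**Step 11**
Reactants: 14 (6S,10S)-10-bromochamigra-2,7(14)-diene
Product: 15 (2S,3R,6S,10S)-10-bromo-2,3-epoxychamigr-7(14)-ene (epoxide oxygen on the ring B face anti to C7)
Conditions: mCPBA (1.05 equiv), CH2Cl2, −20 → 0 °C
Reagents that add atoms: 3-chloroperbenzoic acid OOC(=O)c1cccc(Cl)c1
Why: Prilezhaev epoxidation: the peracid reacts faster with the trisubstituted C2=C3 alkene than with the hindered 1,1-disubstituted C7=C14, and from the ring B face anti to the axial C7, which sets C2 and C3.

**Step 12**
Reactants: 15 (2S,3R,6S,10S)-10-bromo-2,3-epoxychamigr-7(14)-ene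
Product: 16 (2R,3R,6S,10S)-10-bromo-2-chlorochamigr-7(14)-en-3-ol
Conditions: Li2CuCl4 (2 equiv), THF, 0 °C → rt
Reagents that add atoms: dilithium tetrachlorocuprate [Li+].[Li+].Cl[Cu-2](Cl)(Cl)Cl
Why: Nucleophilic (SN2-type) chlorohydrin formation: chloride attacks the secondary carbon C2 with inversion in a trans-diaxial opening (Fürst–Plattner rule), giving C2–Cl axial and syn to C7 and leaving the tertiary C3–O bond intact.

**Step 13**
Reactants: 16 (2R,3R,6S,10S)-10-bromo-2-chlorochamigr-7(14)-en-3-ol
Product: 17 (2R,3R,6S,10S)-3,10-dibromo-2-chlorochamigr-7(14)-ene (CNP0280843.3)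
Conditions: 1-bromo-N,N,2-trimethylprop-1-en-1-amine (1.5 equiv), CH2Cl2, 0 °C → rt
Reagents that add atoms: 1-bromo-N,N,2-trimethylprop-1-en-1-amine CC(C)=C(Br)N(C)C
Why: Neutral conversion of a tertiary alcohol into the bromide with an α-bromoenamine: the O-imidoyl leaving group departs with anchimeric help from the antiperiplanar (trans-diaxial) C2 chlorine and bromide opens the chloronium ion axially at the tertiary C3, so C3 is substituted with retention and Br ends trans to Cl; no free HBr is present to add to C7=C14.

**Compound list**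
1 | 3-methylbut-2-en-1-ol (prenol) | CC(C)=CCO | starting material
2 | (2S)-2-bromo-3-chloro-3-methylbutan-1-ol | OC[C@H](Br)C(C)(C)Cl | intermediate
3 | (2S)-2-bromo-3-chloro-3-methylbutyl trifluoromethanesulfonate | O=S(=O)(OC[C@H](Br)C(C)(C)Cl)C(F)(F)F | intermediate
4 | 3-acetyloxolan-2-one (2-acetyl-γ-butyrolactone, racemic) | CC(=O)C1CCOC1=O | starting material
5 | dilithium dienolate of 3-acetyloxolan-2-one (not isolated) | [Li+].[Li+].C=C([O-])C1=C([O-])OCC1 | intermediate
6 | 3-[(4S)-4-bromo-5-chloro-5-methylhexanoyl]oxolan-2-one (epimers at the lactone α-carbon) | O=C1OCCC1C(=O)CC[C@H](Br)C(C)(C)Cl | intermediate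
7 | (5S,9S)-9-bromo-10,10-dimethyl-2-oxaspiro[4.5]decane-1,6-dione | O=C1CC[C@H](Br)C(C)(C)[C@]12C(=O)OCC2 | intermediate
8 | (5S,9S)-9-bromo-10,10-dimethyl-2-oxaspiro[4.5]decane-1,6-diol (epimers at C1 and C6) | OC1CC[C@H](Br)C(C)(C)[C@]12C(O)OCC2 | intermediate
9 | (2S,4S)-4-bromo-2-ethenyl-2-(2-hydroxyethyl)-3,3-dimethylcyclohexan-1-ol (epimers at C1) | OC1CC[C@H](Br)C(C)(C)[C@]1(CCO)C=C | intermediate
10 | 2-[(1S,3S)-3-bromo-1-ethenyl-2,2-dimethyl-6-oxocyclohexyl]acetaldehyde | O=C1CC[C@H](Br)C(C)(C)[C@]1(CC=O)C=C | intermediate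
11 | (2S,4S)-4-bromo-2-ethenyl-2-[(2Z)-3-iodobut-2-en-1-yl]-3,3-dimethylcyclohexan-1-one | O=C1CC[C@H](Br)C(C)(C)[C@]1(C/C=C(\I)C)C=C | intermediate
12 | 9-{2-[(1R,3S)-3-bromo-1-[(2Z)-3-iodobut-2-en-1-yl]-2,2-dimethyl-6-oxocyclohexyl]ethyl}-9-borabicyclo[3.3.1]nonane (not isolated) | O=C1CC[C@H](Br)C(C)(C)[C@]1(C/C=C(\I)C)CCB1C2CCCC1CCC2 | intermediate
13 | (4S,6R)-4-bromo-5,5,9-trimethylspiro[5.5]undec-8-en-1-one [(6R,10S)-10-bromochamigr-2-en-7-one] | O=C1CC[C@H](Br)C(C)(C)[C@]12CCC(C)=CC2 | intermediate
14 | (6S,8S)-8-bromo-3,7,7-trimethyl-11-methylidenespiro[5.5]undec-2-ene [(6S,10S)-10-bromochamigra-2,7(14)-diene] | C=C1CC[C@H](Br)C(C)(C)[C@]12CCC(C)=CC2 | intermediate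
15 | (2S,3R,6S,10S)-10-bromo-2,3-epoxychamigr-7(14)-ene (oxygen anti to C7) | C=C1CC[C@H](Br)C(C)(C)[C@]12CC[C@@]3(C)O[C@H]3C2 | intermediate
16 | (2R,3R,6S,10S)-10-bromo-2-chlorochamigr-7(14)-en-3-ol | C=C1CC[C@H](Br)C(C)(C)[C@]12CC[C@@](C)(O)[C@H](Cl)C2 | intermediate
17 | (2R,3R,6S,10S)-3,10-dibromo-2-chlorochamigr-7(14)-ene | C=C1CC[C@H](Br)C(C)(C)[C@]12CC[C@@](C)(Br)[C@H](Cl)C2 | target

**Step count and risks**
Total steps: 13. Longest linear sequence: 13 steps (from 1; 4 enters at step 3).

Steps most likely to fail:

1. Step 4. The bromonium or tertiary cation may be captured by the enol oxygen, or lose a proton, instead of forming the congested C6–C11 bond; a boat-like closure would erode the C6 configuration. Fallback, setting out from 3 and returning at 7: methyl acetoacetate is doubly deprotonated with LDA to the dilithium dienolate of methyl acetoacetate F1, which is alkylated with 3 to give methyl (6S)-6-bromo-7-chloro-7-methyl-3-oxooctanoate F2. SnCl4 then closes ring A at an enol carbon that carries only hydrogen (the established, less congested case) to give methyl (5S)-5-bromo-6,6-dimethyl-2-oxocyclohexane-1-carboxylate F3. The sodium enolate of F3 opens ethylene oxide from the face anti to the axial methyl on C11, and the resulting alkoxide lactonizes onto the methyl ester to give 7.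

2. Step 12. Lewis-acid-assisted opening of the epoxide at the tertiary C3, or rearrangement of the epoxide, may compete with SN2 attack at the hindered axial trajectory on C2. Fallback, setting out from 14 and returning at 17: direct bromine chloride addition with tetrabutylammonium dichlorobromate in CH2Cl2 at −78 °C. Bromonium formation is reversible, and trans-diaxial opening at C2 of the bromonium ion on the face anti to C7 gives 17 in one step. The regioisomer from the other bromonium ion, (2R,3R,6S,10S)-2,10-dibromo-3-chlorochamigr-7(14)-ene F4, would be removed by chromatography.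

3. Step 13. Elimination to allylic chlorides, chlorine migration through the chloronium ion, or acid-mediated addition to or isomerization of C7=C14 may compete with bromide capture at C3. Fallback, setting out from 13 and returning at 17: the methylenation is moved to the end so that a strongly acidic bromination can be used. Ketone 13 is epoxidized with mCPBA to (2S,3R,6R,10S)-10-bromo-2,3-epoxychamigran-7-one F5, opened with Li2CuCl4 to (2R,3R,6R,10S)-10-bromo-2-chloro-3-hydroxychamigran-7-one F6, and converted with TMSBr (CH2Cl2, 0 °C) into (2R,3R,6R,10S)-3,10-dibromo-2-chlorochamigran-7-one F7. Tebbe methylenation of F7 then gives 17.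

**Further compounds**
F1 | step 4 | dilithium dienolate of methyl acetoacetate | [Li+].[Li+].C=C([O-])C=C([O-])OC
F2 | step 4 | methyl (6S)-6-bromo-7-chloro-7-methyl-3-oxooctanoate | COC(=O)CC(=O)CC[C@H](Br)C(C)(C)Cl
F3 | step 4 | methyl (5S)-5-bromo-6,6-dimethyl-2-oxocyclohexane-1-carboxylate | COC(=O)C1C(=O)CC[C@H](Br)C1(C)C
F4 | step 12 | (2R,3R,6S,10S)-2,10-dibromo-3-chlorochamigr-7(14)-ene | C=C1CC[C@H](Br)C(C)(C)[C@]12CC[C@@](C)(Cl)[C@H](Br)C2
F5 | step 13 | (2S,3R,6R,10S)-10-bromo-2,3-epoxychamigran-7-one | O=C1CC[C@H](Br)C(C)(C)[C@]12CC[C@@]3(C)O[C@H]3C2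
F6 | step 13 | (2R,3R,6R,10S)-10-bromo-2-chloro-3-hydroxychamigran-7-one | O=C1CC[C@H](Br)C(C)(C)[C@]12CC[C@@](C)(O)[C@H](Cl)C2
F7 | step 13 | (2R,3R,6R,10S)-3,10-dibromo-2-chlorochamigran-7-one | O=C1CC[C@H](Br)C(C)(C)[C@]12CC[C@@](C)(Br)[C@H](Cl)C2
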